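**Plan**

1. Hydrindane locants: C1 acetyl, C2 angelate, C3a/C7a trans fusion, C4 methylidene, C6 acetate, C7 isopropyl.
2. Retrosynthesis: the acyl groups come off and the C1 acetyl goes back to a silyl-protected carbinol. The six-membered ring is then cut at C5–C6 (carbonyl–ene closure of a C6 aldehyde onto a C3a isopropenyl group). Finally C7–C7a and C1–C(carbinol) are cut together.
3. The last cut is possible because C7a and C1 are the β- and α-carbons of a cyclopentenone whose carbonyl is C2. The five-membered ring is bought intact, and the C3a isopropenyl group later supplies C4, C5 and the methylidene carbon.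
4. Forward: (R)-4-silyloxycyclopentenone → (R)-4-isopropenylcyclopentenone; three-component Michael–aldol coupling; redox adjustment to a keto aldehyde; Type II ene closure of the cyclohexane; acetate, C2 reduction, angelate, final oxidation.
5. Stereochemistry: C3a from the starting enone (cuprate anti to OSi); C7a and C1 by two successive anti additions; C7 by the geometrically defined ketene acetal in an open transition state; C6 by the ene chair (oxygen axial); C2 by hydride attack anti to the C1 side chain.

Key step: step 4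

Remark: the carbinol carbon made in step 4 is not controlled and is drawn without configuration in compounds 11–18, 21 and 22 (epimer pairs), because step 13 turns it into the ketone.

**Route**

Step 1
Reactants: 1 (R)-4-(tert-butyldimethylsilyloxy)cyclopent-2-en-1-one; 2 isopropenylmagnesium bromide
Product: 4 (3S,4R)-4-(tert-butyldimethylsilyloxy)-3-(prop-1-en-2-yl)cyclopentan-1-one, via TMS enol ether 3 (not isolated)
Conditions: 2, CuBr·SMe2 (10 mol %), TMSCl, THF, −78 °C; then 1 M HCl, THF, 0 °C
Reagents that add atoms: none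
Why: Copper-catalysed, TMSCl-accelerated conjugate addition of the alkenyl Grignard reagent should occur anti to the silyloxy group, as in cuprate additions to 4-silyloxycyclopentenones, which sets the future C3a centre; the enol silane is hydrolysed by the brief acidic work-up.

Step 2
Reactants: 4 (3S,4R)-4-(tert-butyldimethylsilyloxy)-3-(prop-1-en-2-yl)cyclopentan-1-one
Product: 5 (R)-4-(prop-1-en-2-yl)cyclopent-2-en-1-one
Conditions: DBU (1.1 equiv), CH2Cl2, −20 → 0 °C, short contact
Reagents that add atoms: none
Why: E1cB elimination of the β-silyloxy group through the C5 enolate should give the 4-substituted enone without touching the isopropenyl-bearing centre, and low temperature limits γ-deprotonation of the product.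

Step 3
Reactants: 6 methyl 3-methylbutanoate
Product: 8 (E)-1-methoxy-3-methyl-1-(trimethylsilyloxy)but-1-ene, via lithium enolate 7 (not isolated)
Conditions: LDA, THF, −78 °C; TMSCl, −78 °C → rt; non-aqueous work-up, distillation
Reagents that add atoms: chlorotrimethylsilane, C[Si](C)(C)Cl
Why: Kinetic enolisation with LDA in THF without a polar cosolvent should give the enolate with isopropyl trans to O–Li, and O-silylation fixes this as the (E)-ketene acetal, a single geometry being wanted for the diastereoselection of step 4.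

Step 4
Reactants: 5 (R)-4-(prop-1-en-2-yl)cyclopent-2-en-1-one; 8 (E)-1-methoxy-3-methyl-1-(trimethylsilyloxy)but-1-ene; 9 acetaldehyde
Product: 12 methyl (2S)-2-[(1S,2S,5R)-2-(1-hydroxyethyl)-3-oxo-5-(prop-1-en-2-yl)cyclopentyl]-3-methylbutanoate, via enol silane 10 (not isolated), via aldol TMS ether 11 (not isolated)
Conditions: 5, 8, TrSbCl6 (5 mol %), CH2Cl2, −78 °C; then MeCHO, −78 °C; then 1 M HCl, THF, 0 °C
Reagents that add atoms: none
Why: The trityl salt activates enone 5, the ketene acetal carbon adds to C7a (Mukaiyama–Michael) with silyl transfer to the C2 oxygen so that enol silane 10 forms regiospecifically (C1=C2), and the same catalyst then mediates the Mukaiyama aldol of 10 with acetaldehyde at C1 before acid work-up cleaves TMS ether 11. The closest known reaction is the trityl-salt-catalysed tandem Michael–aldol coupling of silyl nucleophiles, cycloalkenones and aldehydes, the silicon counterpart of three-component couplings on cyclopentenones. No ring is closed: the cyclopentanone is present from the start and two acyclic C–C bonds (C7–C7a and C1–carbinol carbon) are made. C7a is set by attack anti to the C3a isopropenyl group and C1 by attack on the aldehyde anti to the new C7a branch (the 1,7a-trans product is also the more stable), while C7 is set in an open transition state with the acetal C=C anti to the enone C=C and away from the catalyst-bound carbonyl, the acetal hydrogen over the ring and the isopropyl group outside, which corresponds to (7S); the carbinol centre is not controlled and need not be. The step needs 1,4- rather than 1,2-addition (expected for a silyl ketene acetal under Lewis-acid catalysis), reaction of the aldehyde with the enol silane and not with the isopropenyl group (the enol silane is by far the better π-nucleophile at −78 °C), and simple diastereoselection at C7, which rests on the defined geometry of 8 and is the least secure point.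

Step 5
Reactants: 12 methyl (2S)-2-[(1S,2S,5R)-2-(1-hydroxyethyl)-3-oxo-5-(prop-1-en-2-yl)cyclopentyl]-3-methylbutanoate
Product: 13 methyl (2S)-2-[(1S,2S,5R)-2-[1-(tert-butyldimethylsilyloxy)ethyl]-3-oxo-5-(prop-1-en-2-yl)cyclopentyl]-3-methylbutanoate
Conditions: TBSOTf, 2,6-lutidine, CH2Cl2, −78 °C
Reagents that add atoms: tert-butyldimethylsilyl triflate, CC(C)(C)[Si](C)(C)OS(=O)(=O)C(F)(F)F
Why: Silylation of the secondary carbinol with a silyl triflate and a hindered pyridine at low temperature should outrun ketone enolisation and aldol dehydration, and it masks the future acetyl oxygen until the last step.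

Step 6
Reactants: 13 methyl (2S)-2-[(1S,2S,5R)-2-[1-(tert-butyldimethylsilyloxy)ethyl]-3-oxo-5-(prop-1-en-2-yl)cyclopentyl]-3-methylbutanoate
Product: 14 (2S)-2-[(1R,2R,5R)-2-[1-(tert-butyldimethylsilyloxy)ethyl]-3-hydroxy-5-(prop-1-en-2-yl)cyclopentyl]-3-methylbutan-1-ol (ring carbinol epimers)
Conditions: DIBAL-H (5 equiv), CH2Cl2, −78 → 0 °C; Rochelle salt
Reagents that add atoms: none
Why: Exhaustive DIBAL-H reduction takes the ester to the primary alcohol (future C6) and the ketone to the alcohol under non-basic conditions that should not move the silyl group, and the C2 epimer mixture is removed again in the next step.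

Step 7
Reactants: 14 (2S)-2-[(1R,2R,5R)-2-[1-(tert-butyldimethylsilyloxy)ethyl]-3-hydroxy-5-(prop-1-en-2-yl)cyclopentyl]-3-methylbutan-1-ol
Product: 15 (2S)-2-[(1R,2S,5R)-2-[1-(tert-butyldimethylsilyloxy)ethyl]-3-oxo-5-(prop-1-en-2-yl)cyclopentyl]-3-methylbutanal
Conditions: Dess–Martin periodinane (3 equiv), NaHCO3, CH2Cl2, 0 °C → rt; used crude
Reagents that add atoms: none
Why: Buffered Dess–Martin oxidation of both hydroxyl groups should return the C2 ketone and give the C6 aldehyde without epimerising the α-centres C1 and C7.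

Step 8
Reactants: 15 (2S)-2-[(1R,2S,5R)-2-[1-(tert-butyldimethylsilyloxy)ethyl]-3-oxo-5-(prop-1-en-2-yl)cyclopentyl]-3-methylbutanal
Product: 16 (1S,3aR,6R,7S,7aR)-1-[1-(tert-butyldimethylsilyloxy)ethyl]-6-hydroxy-4-methylidene-7-(propan-2-yl)octahydro-2H-inden-2-one
Conditions: Me2AlCl (2.5 equiv), CH2Cl2, −78 → −40 °C
Reagents that add atoms: none
Why: Type II carbonyl–ene cyclisation, in which the aldehyde carbon bonds to the terminal alkene carbon (C5–C6) through a chair with isopropyl equatorial and the trans fusion diequatorial; the carbonyl oxygen must be axial to reach a hydrogen of the allylic methyl group, which should give the axial (6R) alcohol and the C4 methylidene, while the ketone has no alkene within reach.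

Step 9
Reactants: 16 (1S,3aR,6R,7S,7aR)-1-[1-(tert-butyldimethylsilyloxy)ethyl]-6-hydroxy-4-methylidene-7-(propan-2-yl)octahydro-2H-inden-2-one
Product: 17 (1S,3aR,6R,7S,7aR)-1-[1-(tert-butyldimethylsilyloxy)ethyl]-4-methylidene-2-oxo-7-(propan-2-yl)octahydro-1H-inden-6-yl acetate
Conditions: Ac2O, DMAP (cat.), pyridine, CH2Cl2, 0 °C → rt
Reagents that add atoms: acetic anhydride, CC(=O)OC(C)=O
Why: DMAP-catalysed acetylation of the axial secondary alcohol (a neomenthol-like environment) should proceed at or below room temperature, where the β-silyloxy ketone is stable to the weak amine bases.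

Step 10
Reactants: 17 (1S,3aR,6R,7S,7aR)-1-[1-(tert-butyldimethylsilyloxy)ethyl]-4-methylidene-2-oxo-7-(propan-2-yl)octahydro-1H-inden-6-yl acetate
Product: 18 (1R,2S,3aR,6R,7S,7aR)-1-[1-(tert-butyldimethylsilyloxy)ethyl]-2-hydroxy-4-methylidene-7-(propan-2-yl)octahydro-1H-inden-6-yl acetate
Conditions: L-Selectride (1.2 equiv), THF, −78 °C; H2O quench at −78 °C
Reagents that add atoms: none
Why: The bulky borohydride should attack the cyclopentanone from the face opposite the adjacent C1 side chain and give the 1,2-cis (2S) alcohol, as in selectride reductions of 2-substituted cyclopentanones, while the acetate is left alone at −78 °C.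

Step 11
Reactants: 18 (1R,2S,3aR,6R,7S,7aR)-1-[1-(tert-butyldimethylsilyloxy)ethyl]-2-hydroxy-4-methylidene-7-(propan-2-yl)octahydro-1H-inden-6-yl acetate; 19 angelic acid
Product: 21 (1R,2S,3aR,6R,7S,7aR)-6-acetoxy-1-[1-(tert-butyldimethylsilyloxy)ethyl]-4-methylidene-7-(propan-2-yl)octahydro-1H-inden-2-yl (2Z)-2-methylbut-2-enoate, via mixed anhydride 20 (not isolated)
Conditions: 19, 2,4,6-trichlorobenzoyl chloride, Et3N, toluene, rt; then 18, toluene, 80 °C (no DMAP)
Reagents that add atoms: none
Why: Yamaguchi-type esterification through the preformed angelic 2,4,6-trichlorobenzoic mixed anhydride, heated with the alcohol without a nucleophilic catalyst, is the established way to put an angelate on a hindered alcohol with little Z→E isomerisation to the tiglate.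

Step 12
Reactants: 21 (1R,2S,3aR,6R,7S,7aR)-6-acetoxy-1-[1-(tert-butyldimethylsilyloxy)ethyl]-4-methylidene-7-(propan-2-yl)octahydro-1H-inden-2-yl (2Z)-2-methylbut-2-enoate
Product: 22 (1S,2S,3aR,6R,7S,7aR)-6-acetoxy-1-(1-hydroxyethyl)-4-methylidene-7-(propan-2-yl)octahydro-1H-inden-2-yl (2Z)-2-methylbut-2-enoate
Conditions: HF·pyridine, pyridine, THF, 0 °C → rt
Reagents that add atoms: none
Why: Buffered HF·pyridine should cleave the secondary TBS ether without touching the two esters or the exocyclic alkene, and the weakly acidic medium disfavours 1,3-migration of the angelate.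

Step 13
Reactants: 22 (1S,2S,3aR,6R,7S,7aR)-6-acetoxy-1-(1-hydroxyethyl)-4-methylidene-7-(propan-2-yl)octahydro-1H-inden-2-yl (2Z)-2-methylbut-2-enoate
Product: 23 (1R,2S,3aR,6R,7S,7aR)-1-acetyl-6-acetoxy-4-methylidene-7-(propan-2-yl)octahydro-1H-inden-2-yl (2Z)-2-methylbut-2-enoate
Conditions: Dess–Martin periodinane, NaHCO3, CH2Cl2, 0 °C → rt
Reagents that add atoms: none
Why: Buffered Dess–Martin oxidation converts either carbinol epimer into the methyl ketone under neutral conditions, so the β-acyloxy ketone should neither lose angelate nor epimerise at C1.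

**Compound list**

1 | (R)-4-(tert-butyldimethylsilyloxy)cyclopent-2-en-1-one | CC(C)(C)[Si](C)(C)O[C@@H]1CC(=O)C=C1 | starting material
2 | isopropenylmagnesium bromide | CC(=C)[Mg]Br | starting material
3 | tert-butyl(dimethyl){[(1R,2S)-2-(prop-1-en-2-yl)-4-(trimethylsilyloxy)cyclopent-3-en-1-yl]oxy}silane | CC(C)(C)[Si](C)(C)O[C@@H]1CC(O[Si](C)(C)C)=C[C@H]1C(C)=C | intermediate (not isolated)
4 | (3S,4R)-4-(tert-butyldimethylsilyloxy)-3-(prop-1-en-2-yl)cyclopentan-1-one | CC(C)(C)[Si](C)(C)O[C@@H]1CC(=O)C[C@H]1C(C)=C | intermediate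
5 | (R)-4-(prop-1-en-2-yl)cyclopent-2-en-1-one | O=C1C=C[C@H](C(C)=C)C1 | intermediate
6 | methyl 3-methylbutanoate (methyl isovalerate) | COC(=O)CC(C)C | starting material
7 | lithium 1-methoxy-3-methylbut-1-en-1-olate (isopropyl trans to O–Li) | CC(C)/C=C(/[O-])OC.[Li+] | intermediate (not isolated)
8 | (E)-1-methoxy-3-methyl-1-(trimethylsilyloxy)but-1-ene | CC(C)/C=C(/O[Si](C)(C)C)OC | intermediate
9 | acetaldehyde | CC=O | starting material
10 | methyl (2S)-3-methyl-2-[(1S,5R)-5-(prop-1-en-2-yl)-3-(trimethylsilyloxy)cyclopent-2-en-1-yl]butanoate | COC(=O)[C@@H](C(C)C)[C@@H]1C=C(O[Si](C)(C)C)C[C@H]1C(C)=C | intermediate (not isolated)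
11 | methyl (2S)-3-methyl-2-[(1S,2S,5R)-3-oxo-5-(prop-1-en-2-yl)-2-[1-(trimethylsilyloxy)ethyl]cyclopentyl]butanoate | COC(=O)[C@@H](C(C)C)[C@@H]1[C@@H](C(C)O[Si](C)(C)C)C(=O)C[C@H]1C(C)=C | intermediate (not isolated)
12 | methyl (2S)-2-[(1S,2S,5R)-2-(1-hydroxyethyl)-3-oxo-5-(prop-1-en-2-yl)cyclopentyl]-3-methylbutanoate | COC(=O)[C@@H](C(C)C)[C@@H]1[C@@H](C(C)O)C(=O)C[C@H]1C(C)=C | intermediate
13 | methyl (2S)-2-[(1S,2S,5R)-2-[1-(tert-butyldimethylsilyloxy)ethyl]-3-oxo-5-(prop-1-en-2-yl)cyclopentyl]-3-methylbutanoate | COC(=O)[C@@H](C(C)C)[C@@H]1[C@@H](C(C)O[Si](C)(C)C(C)(C)C)C(=O)C[C@H]1C(C)=C | intermediate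
14 | (2S)-2-[(1R,2R,5R)-2-[1-(tert-butyldimethylsilyloxy)ethyl]-3-hydroxy-5-(prop-1-en-2-yl)cyclopentyl]-3-methylbutan-1-ol | OC[C@@H](C(C)C)[C@@H]1[C@@H](C(C)O[Si](C)(C)C(C)(C)C)C(O)C[C@H]1C(C)=C | intermediate
15 | (2S)-2-[(1R,2S,5R)-2-[1-(tert-butyldimethylsilyloxy)ethyl]-3-oxo-5-(prop-1-en-2-yl)cyclopentyl]-3-methylbutanal | O=C[C@@H](C(C)C)[C@@H]1[C@@H](C(C)O[Si](C)(C)C(C)(C)C)C(=O)C[C@H]1C(C)=C | intermediate
16 | (1S,3aR,6R,7S,7aR)-1-[1-(tert-butyldimethylsilyloxy)ethyl]-6-hydroxy-4-methylidene-7-(propan-2-yl)octahydro-2H-inden-2-one | C=C1C[C@@H](O)[C@@H](C(C)C)[C@@H]2[C@@H](C(C)O[Si](C)(C)C(C)(C)C)C(=O)C[C@@H]12 | intermediate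
17 | (1S,3aR,6R,7S,7aR)-1-[1-(tert-butyldimethylsilyloxy)ethyl]-4-methylidene-2-oxo-7-(propan-2-yl)octahydro-1H-inden-6-yl acetate | C=C1C[C@@H](OC(C)=O)[C@@H](C(C)C)[C@@H]2[C@@H](C(C)O[Si](C)(C)C(C)(C)C)C(=O)C[C@@H]12 | intermediate
18 | (1R,2S,3aR,6R,7S,7aR)-1-[1-(tert-butyldimethylsilyloxy)ethyl]-2-hydroxy-4-methylidene-7-(propan-2-yl)octahydro-1H-inden-6-yl acetate | C=C1C[C@@H](OC(C)=O)[C@@H](C(C)C)[C@@H]2[C@@H](C(C)O[Si](C)(C)C(C)(C)C)[C@@H](O)C[C@@H]12 | intermediate
19 | angelic acid, (2Z)-2-methylbut-2-enoic acid | C/C=C(/C)C(=O)O | starting material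
20 | (2Z)-2-methylbut-2-enoic 2,4,6-trichlorobenzoic anhydride | C/C=C(/C)C(=O)OC(=O)c1c(Cl)cc(Cl)cc1Cl | intermediate (not isolated)
21 | (1R,2S,3aR,6R,7S,7aR)-6-acetoxy-1-[1-(tert-butyldimethylsilyloxy)ethyl]-4-methylidene-7-(propan-2-yl)octahydro-1H-inden-2-yl (2Z)-2-methylbut-2-enoate | C=C1C[C@@H](OC(C)=O)[C@@H](C(C)C)[C@@H]2[C@@H](C(C)O[Si](C)(C)C(C)(C)C)[C@@H](OC(=O)/C(C)=C\C)C[C@@H]12 | intermediate
22 | (1S,2S,3aR,6R,7S,7aR)-6-acetoxy-1-(1-hydroxyethyl)-4-methylidene-7-(propan-2-yl)octahydro-1H-inden-2-yl (2Z)-2-methylbut-2-enoate | C=C1C[C@@H](OC(C)=O)[C@@H](C(C)C)[C@@H]2[C@@H](C(C)O)[C@@H](OC(=O)/C(C)=C\C)C[C@@H]12 | intermediate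
23 | (1R,2S,3aR,6R,7S,7aR)-1-acetyl-6-acetoxy-4-methylidene-7-(propan-2-yl)octahydro-1H-inden-2-yl (2Z)-2-methylbut-2-enoate (CNP0322881.1) | C=C1C[C@@H](OC(C)=O)[C@@H](C(C)C)[C@@H]2[C@@H](C(C)=O)[C@@H](OC(=O)/C(C)=C\C)C[C@@H]12 | target

**Step count and risks**

Total: 13 steps. Longest linear sequence: 12 steps from compound 1 (steps 1, 2, 4–13); step 3 is a one-step side branch.

Steps most likely to fail:

Step 4. The open transition states that differ at C7 may lie close in energy, so simple diastereoselection could be poor, and the aldol stage could stall through competing silyl transfer. The fallback makes the same two bonds through metal enolates. It sets out from 5, 6 and 9: LDA converts 6 into lithium enolate 7, which is added to enone 5 in THF/DMPU at −78 °C to give the lithium ketone enolate F1. Trapping with acetaldehyde 9 gives the lithium aldolate F2, and aqueous quench returns to the route at 12. The closed, chelated transition state of the enolate Michael addition responds to enolate geometry (deprotonation in THF alone or with DMPU), which gives a second handle on C7.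

Step 8. A stepwise, cation-like closure instead of the concerted ene pathway would erode facial selectivity at the aldehyde and leave the oxygen equatorial. The fallback sets out from 15 and keeps the material: the 6-epimer of 16, the equatorial alcohol F3, is treated with acetic acid under Mitsunobu conditions (PPh3, DIAD, toluene, 0 °C → rt). This inverts C6 and gives acetate 17 directly, so the route is rejoined at 17 and step 9 is skipped.

Step 2. The γ-hydrogen of 5 is also allylic to the isopropenyl group, so DBU may deprotonate the product, leading to racemisation or migration of the alkene into conjugation. The fallback improves the leaving group instead of using a strong amidine base. It sets out from 4: aqueous HF in MeCN at 0 °C gives the hydroxy ketone F4, and MsCl/Et3N in CH2Cl2 at −78 → −20 °C forms the mesylate F5, which eliminates under these much milder conditions and returns to the route at 5.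

Further compounds
F1 | step 4 | lithium (3S,4R)-3-[(2S)-1-methoxy-3-methyl-1-oxobutan-2-yl]-4-(prop-1-en-2-yl)cyclopent-1-en-1-olate | COC(=O)[C@@H](C(C)C)[C@@H]1C=C([O-])C[C@H]1C(C)=C.[Li+]
F2 | step 4 | lithium alkoxide of 12 (lithium aldolate) | COC(=O)[C@@H](C(C)C)[C@@H]1[C@@H](C(C)[O-])C(=O)C[C@H]1C(C)=C.[Li+]
F3 | step 8 | (1S,3aR,6S,7S,7aR)-1-[1-(tert-butyldimethylsilyloxy)ethyl]-6-hydroxy-4-methylidene-7-(propan-2-yl)octahydro-2H-inden-2-one | C=C1C[C@H](O)[C@@H](C(C)C)[C@@H]2[C@@H](C(C)O[Si](C)(C)C(C)(C)C)C(=O)C[C@@H]12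
F4 | step 2 | (3S,4R)-4-hydroxy-3-(prop-1-en-2-yl)cyclopentan-1-one | O[C@@H]1CC(=O)C[C@H]1C(C)=C
F5 | step 2 | (1R,2S)-4-oxo-2-(prop-1-en-2-yl)cyclopentyl methanesulfonate | CS(=O)(=O)O[C@@H]1CC(=O)C[C@H]1C(C)=C
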